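**Plan**

1. Retrosynthesis: the two phenolic O–CH3 bonds (C5', C8') are cut first, then the benzene ring of the flavene at C4a'–C5' (Moore benzannulation) and at C8'–C8a' (organolithium addition), which leaves a 2-phenyl-4H-pyran and a C4 unit from dimethyl squarate.
2. Enabling feature: the ring C4a'–C5'–C6'–C7'–C8'–C8a' has para oxygens on C5' and C8' and OMe on C7', and C8a'=C4a' is the enol ether double bond of a monocyclic 4H-pyran, which can act as the alkenyl arm of a 4-alkenyl-4-hydroxy-3-methoxycyclobutenone.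
3. The pyran is cut at O1'–C2' and C3'–C4' (hetero-Diels–Alder of an enal with α-methoxystyrene), the side chain at C4'=C4a' and C1–CHO (two Wittig reactions from a C1 ketone), and ring A by a Robinson annulation on dihydrocarvone.
4. Forward order: ring B (chiral pool), ring A, oxygen transposition C3 to C1, C1 side chain, pyran ring, benzene ring last, then the methyl ethers.
5. Stereochemistry: C7 from (+)-dihydrocarvone; C10 from the (R)-1-phenylethylamine imine Michael addition; C5 from Li/NH3 (trans fusion); C4 from α-face Rubottom oxidation; C1 from α-face protonation of an exocyclic enol ether; C4' from a Felkin–Anh-type hetero-Diels–Alder addition next to C1.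

Key step: step 16

Remark (material): commercial (+)-dihydrocarvone contains some C2 epimer; both epimers give the same enamine in step 1, so it is used as supplied.
Remark (numbering): eudesmane numbering is used for the decalin (C10 bears the angular methyl, C4 the carbinol methyl, C7 the isopropenyl group; α = below, β = above in the usual drawing); primed numbers are flavene numbers. The ketal carbon of 25 and the carbinol carbon of 31 are carried as mixtures because both centres disappear.

**Step 1**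
Reactants: 1 (+)-dihydrocarvone; 2 (R)-1-phenylethylamine; 3 ethyl vinyl ketone
Product: 6 (2S,5R)-2-methyl-2-(3-oxopentyl)-5-(prop-1-en-2-yl)cyclohexan-1-one, via dihydrocarvone imine 4 (not isolated), via Michael-adduct imine 5 (not isolated)
Conditions: 2 (1.1 equiv), TsOH (cat.), toluene, reflux, Dean–Stark; then 3, THF, 40 °C; then 10% aq. AcOH, rt
Reagents that add atoms: ethyl vinyl ketone 3, C=CC(=O)CC; water, O
Why: Chiral-imine Michael addition in which the more substituted secondary enamine tautomer of 4 adds to 3 through a compact aza-ene-type transition state on the face away from the phenyl group of the auxiliary, so the (R)-amine should place the oxopentyl chain trans and the methyl group cis to the isopropenyl group (quaternary centre, future C10) against the weaker intrinsic bias of the ring, and hydrolysis then releases the auxiliary.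

**Step 2**
Reactants: 6 (2S,5R)-2-methyl-2-(3-oxopentyl)-5-(prop-1-en-2-yl)cyclohexan-1-one
Product: 7 (+)-α-cyperone (eudesma-4,11-dien-3-one)
Conditions: NaOMe (0.3 equiv), MeOH, rt → 50 °C
Reagents that add atoms: none
Why: Base-mediated intramolecular aldol condensation (second stage of a Robinson annulation) can close only the six-membered enone and touches no stereocentre.

**Step 3**
Reactants: 7 (+)-α-cyperone
Product: 9 3-(trimethylsilyloxy)-5αH-eudesma-3,11-diene, via lithium enolate 8 (not isolated)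
Conditions: Li, NH3(l), THF, t-BuOH (1 equiv), −78 °C; isoprene; NH3 off; then TMSCl, Et3N, THF, −78 → 0 °C
Reagents that add atoms: chlorotrimethylsilane, C[Si](C)(C)Cl
Why: Dissolving-metal reduction of the enone gives regiospecifically the C3–C4 enolate with the trans ring fusion (axial protonation of the β-carbanion sets 5α-H) while the isolated isopropenyl group is inert, and O-silylation of that enolate fixes the double bond position (reductive silylation).

**Step 4**
Reactants: 9 3-(trimethylsilyloxy)-5αH-eudesma-3,11-diene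
Product: 12 4α-hydroxy-5αH-eudesm-11-en-3-one, via silyloxy epoxide 10 (not isolated), via silyloxy ketone 11 (not isolated)
Conditions: mCPBA (1.05 equiv), CH2Cl2, −20 °C; then 1 M HCl, THF, 0 °C
Reagents that add atoms: mCPBA, OOC(=O)c1cccc(Cl)c1
Why: Rubottom oxidation in which the electron-rich tetrasubstituted silyl enol ether is epoxidised much faster than the 1,1-disubstituted isopropenyl group and from the α face, because the β face of C4 is 1,3-diaxial to the angular C10 methyl group, so ring opening, silyl migration and hydrolysis should leave the 4α-hydroxy-4β-methyl centre.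

**Step 5**
Reactants: 12 4α-hydroxy-5αH-eudesm-11-en-3-one
Product: 13 4α-hydroxy-5αH-eudesma-1,11-dien-3-one
Conditions: IBX (2.5 equiv), DMSO, 75 °C
Reagents that add atoms: none
Why: IBX-mediated α,β-dehydrogenation of a ketone is regiochemically unambiguous here because C4 is quaternary and only C2 can enolise, and tertiary alcohols and isolated alkenes are tolerated.

**Step 6**
Reactants: 13 4α-hydroxy-5αH-eudesma-1,11-dien-3-one
Product: 14 1α,2α-epoxy-4α-hydroxy-5αH-eudesm-11-en-3-one
Conditions: 30% aq. H2O2, NaOH (cat.), MeOH, 0 °C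
Reagents that add atoms: hydrogen peroxide, OO
Why: Weitz–Scheffer epoxidation in which the hydroperoxide anion attacks only the electron-poor enone and adds to C1 from the α face, anti to the adjacent axial C10 methyl group, which should give the 1α,2α-epoxide.

**Step 7**
Reactants: 14 1α,2α-epoxy-4α-hydroxy-5αH-eudesm-11-en-3-one
Product: 16 5αH-eudesma-2,11-diene-1α,4α-diol, via epoxy hydrazone 15 (not isolated)
Conditions: N2H4·H2O (3 equiv), AcOH (cat.), MeOH, 0 °C → rt, argon
Reagents that add atoms: none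
Why: Wharton transposition in which the epoxy hydrazone opens to an allylic diazene that loses N2, so the oxygen moves from C3 to C1 with the C1–O bond retained (1α-OH) and a C2–C3 double bond is left.

**Step 8**
Reactants: 16 5αH-eudesma-2,11-diene-1α,4α-diol
Product: 17 4α-hydroxy-5αH-eudesma-2,11-dien-1-one
Conditions: Dess–Martin periodinane (1.2 equiv), CH2Cl2, rt
Reagents that add atoms: none
Why: Dess–Martin oxidation affects only the secondary allylic alcohol, the tertiary C4 hydroxyl being unoxidisable.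

**Step 9**
Reactants: 17 4α-hydroxy-5αH-eudesma-2,11-dien-1-one
Product: 18 4α-hydroxy-5αH-eudesm-11-en-1-one
Conditions: [(Ph3P)CuH]6 (0.4 equiv), H2O (2 equiv), toluene (degassed), rt
Reagents that add atoms: none
Why: Copper hydride conjugate reduction delivers hydride to C3 of the enone only, isolated alkenes such as the isopropenyl group being inert to this reagent, and protonation of the copper enolate gives the saturated C1 ketone without a new stereocentre.

**Step 10**
Reactants: 18 4α-hydroxy-5αH-eudesm-11-en-1-one; 19 (methoxymethyl)triphenylphosphonium chloride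
Product: 21 4α-hydroxy-5αH-eudesm-11-ene-1β-carbaldehyde, via enol ether 20 (not isolated)
Conditions: 19 (4 equiv), KN(SiMe3)2 (3.8 equiv), THF, 0 → 60 °C; then 1 M HCl, THF, 0 °C → rt
Reagents that add atoms: (methoxymethyl)triphenylphosphonium chloride 19, COC[P+](c1ccccc1)(c1ccccc1)c1ccccc1.[Cl-]; water, O
Why: Wittig methoxymethylenation of the hindered C1 ketone with excess non-stabilised ylide followed by enol ether hydrolysis, in which kinetic protonation of C1 occurs axially from the α face, anti to the neighbouring axial C10 methyl group (the face that small reagents use on 10-methyl-1-decalones), so the formyl group should end up equatorial (1β) provided the conditions stay mild enough to avoid equilibration.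

**Step 11**
Reactants: 21 4α-hydroxy-5αH-eudesm-11-ene-1β-carbaldehyde; 22 (triphenylphosphoranylidene)acetaldehyde
Product: 23 (E)-3-(4α-hydroxy-5αH-eudesm-11-en-1β-yl)prop-2-enal
Conditions: 22 (1.3 equiv), toluene, 90 °C
Reagents that add atoms: (triphenylphosphoranylidene)acetaldehyde 22, O=CC=P(c1ccccc1)(c1ccccc1)c1ccccc1
Why: Wittig olefination with a stabilised formylmethylene ylide under neutral conditions gives the E-enal and should not epimerise the α-branched aldehyde at C1.

**Step 12**
Reactants: 23 (E)-3-(4α-hydroxy-5αH-eudesm-11-en-1β-yl)prop-2-enal; 24 α-methoxystyrene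
Product: 25 4-(4α-hydroxy-5αH-eudesm-11-en-1β-yl)-2-methoxy-2-phenyl-3,4-dihydro-2H-pyran (C4 as C4' of the target; both ketal epimers)
Conditions: 24 (5 equiv), Eu(fod)3 (10 mol %; fod = 6,6,7,7,8,8,8-heptafluoro-2,2-dimethyloctane-3,5-dionate), hexane, rt → 50 °C, sealed tube
Reagents that add atoms: α-methoxystyrene 24, C=C(OC)c1ccccc1
Why: Lewis-acid-catalysed inverse-electron-demand hetero-Diels–Alder reaction of the enal as 1-oxadiene with a 1,1-disubstituted enol ether, whose nucleophilic CH2 terminus bonds to C4' while the aldehyde oxygen bonds to the ketal carbon, and in which C4' should be set by a staggered Felkin–Anh-type approach with the quaternary C10 anti to the forming C3'–C4' bond, the ring CH2 (C2) inside and H1 outside, which leads to the configuration of the target.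

**Step 13**
Reactants: 25 4-(4α-hydroxy-5αH-eudesm-11-en-1β-yl)-2-methoxy-2-phenyl-3,4-dihydro-2H-pyran
Product: 26 2-phenyl-4-[4α-(trimethylsilyloxy)-5αH-eudesm-11-en-1β-yl]-4H-pyran
Conditions: TMSOTf (2.5 equiv), Et3N (4 equiv), CH2Cl2, −78 → 0 °C
Reagents that add atoms: trimethylsilyl triflate, C[Si](C)(C)OS(=O)(=O)C(F)(F)F
Why: Silyl triflate/amine elimination of a ketal to an enol ether, in which ionisation to the benzylic oxocarbenium ion and loss of H3' gives the conjugated 2-phenyl-4H-pyran while the same reagent silylates the tertiary alcohol ahead of the organolithium step.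

**Step 14**
Reactants: 27 dimethyl squarate
Product: 29 3-methoxycyclobut-3-ene-1,2-dione, via hydroxycyclobutenone 28 (not isolated)
Conditions: LiAlH(OtBu)3 (1.05 equiv), THF, −78 → −20 °C, aq. work-up; then conc. HCl (cat.), CH2Cl2, rt
Reagents that add atoms: none
Why: The hindered aluminium hydride reduces one vinylogous ester carbonyl of the squarate and stops there, and acid then shifts the hydroxyl through the methoxy-stabilised cyclobutenyl cation with loss of methanol to give the semisquarate.

**Step 15**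
Reactants: 26 2-phenyl-4-[4α-(trimethylsilyloxy)-5αH-eudesm-11-en-1β-yl]-4H-pyran; 29 3-methoxycyclobut-3-ene-1,2-dione
Product: 31 4-hydroxy-3-methoxy-4-{6-phenyl-4-[4α-(trimethylsilyloxy)-5αH-eudesm-11-en-1β-yl]-4H-pyran-2-yl}cyclobut-2-en-1-one (both carbinol epimers), via lithiopyran 30 (not isolated)
Conditions: t-BuLi (1.2 equiv), THF, −78 → −20 °C; then 29 (1.3 equiv), THF, −78 °C; sat. aq. NH4Cl
Reagents that add atoms: 3-methoxycyclobut-3-ene-1,2-dione 29, COC1=CC(=O)C1=O
Why: α-Lithiation of a cyclic enol ether at its only O–CH= position (abstraction of C4–H would give an antiaromatic 8π pyranyl anion) followed by 1,2-addition to the ketone-like carbonyl next to the methoxy-bearing carbon, the other carbonyl being deactivated as a vinylogous ester, which fixes the future C8'/C7' oxygen pattern.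

**Step 16**
Reactants: 31 4-hydroxy-3-methoxy-4-{6-phenyl-4-[4α-(trimethylsilyloxy)-5αH-eudesm-11-en-1β-yl]-4H-pyran-2-yl}cyclobut-2-en-1-one
Product: 33 7'-methoxy-2'-phenyl-4'-[4α-(trimethylsilyloxy)-5αH-eudesm-11-en-1β-yl]-4'H-chromene-5',8'-diol, via dienylketene 32 (not isolated)
Conditions: toluene (0.01 M, degassed), 110 °C, argon
Reagents that add atoms: none
Why: Conrotatory 4π opening of the cyclobutenone, with the donor hydroxyl rotating outward, places the pyranyl group cis to the ketene in dienylketene 32. Disrotatory 6π electrocyclisation then bonds the ketene carbon (C5') to C4a' of the pyran enol ether, closing the six-membered carbocycle, and enolisation of the resulting cyclohexadienone gives the hydroquinone. The closest known reaction is the thermal rearrangement of 4-alkenyl- and 4-aryl-4-hydroxycyclobutenones to hydroquinones (Moore cyclisation), which includes adducts of α-lithiated cyclic enol ethers. No stereocentre is created, since the only sp3 carbon formed (C4a') is aromatised, and C4' is not involved. The step needs the outward torquoselectivity of the hydroxyl, an electronic preference of donor substituents, and closure onto carbon instead of lactonisation by the carbinol oxygen, which the cis-disposed enol ether π bond secures, while the oxygen pattern (C5'–OH, C7'–OMe, C8'–OH) follows from the connectivity of 31.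

**Step 17**
Reactants: 33 7'-methoxy-2'-phenyl-4'-[4α-(trimethylsilyloxy)-5αH-eudesm-11-en-1β-yl]-4'H-chromene-5',8'-diol
Product: 34 5',7',8'-trimethoxy-2'-phenyl-4'-[4α-(trimethylsilyloxy)-5αH-eudesm-11-en-1β-yl]-4'H-chromene
Conditions: Me2SO4 (4 equiv), K2CO3 (6 equiv), acetone, reflux, argon (crude 33 used directly)
Reagents that add atoms: dimethyl sulfate, COS(=O)(=O)OC
Why: Williamson methylation of both phenoxides under mild carbonate conditions, to which the tertiary silyl ether, the enol ether and C4' are inert.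

**Step 18**
Reactants: 34 5',7',8'-trimethoxy-2'-phenyl-4'-[4α-(trimethylsilyloxy)-5αH-eudesm-11-en-1β-yl]-4'H-chromene
Product: 35 1β-[(4'S)-5',7',8'-trimethoxy-2'-phenyl-4'H-chromen-4'-yl]-5αH-eudesm-11-en-4α-ol (target)
Conditions: K2CO3 (cat.), MeOH, rt
Reagents that add atoms: none
Why: Carbonate-catalysed methanolysis removes the trimethylsilyl ether, and the flavene enol ether is stable to base.

**Compound list**

1 | (+)-dihydrocarvone, (2R,5R)-2-methyl-5-(prop-1-en-2-yl)cyclohexan-1-one | C=C(C)[C@@H]1CC[C@@H](C)C(=O)C1 | starting material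
2 | (R)-1-phenylethylamine (auxiliary) | C[C@@H](N)c1ccccc1 | starting material
3 | ethyl vinyl ketone (pent-1-en-3-one) | C=CC(=O)CC | starting material
4 | N-[(1R)-1-phenylethyl]imine of 1 | C=C(C)[C@@H]1CC[C@@H](C)C(=N[C@H](C)c2ccccc2)C1 | intermediate
5 | N-[(1R)-1-phenylethyl]imine of 6 | C=C(C)[C@@H]1CC[C@@](C)(CCC(=O)CC)C(=N[C@H](C)c2ccccc2)C1 | intermediate
6 | (2S,5R)-2-methyl-2-(3-oxopentyl)-5-(prop-1-en-2-yl)cyclohexan-1-one | C=C(C)[C@@H]1CC[C@@](C)(CCC(=O)CC)C(=O)C1 | intermediate
7 | (+)-α-cyperone, eudesma-4,11-dien-3-one (7β-isopropenyl, 10β-methyl) | C=C(C)[C@@H]1CC[C@@]2(C)CCC(=O)C(C)=C2C1 | intermediate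
8 | lithium 5αH-eudesma-3,11-dien-3-olate | C=C(C)[C@@H]1CC[C@]2(C)[C@@H](C1)C(C)=C([O-])CC2.[Li+] | intermediate
9 | 3-(trimethylsilyloxy)-5αH-eudesma-3,11-diene | C=C(C)[C@@H]1CC[C@]2(C)[C@@H](C1)C(C)=C(O[Si](C)(C)C)CC2 | intermediate
10 | 3α,4α-epoxy-3β-(trimethylsilyloxy)-5αH-eudesm-11-ene | C=C(C)[C@@H]1CC[C@]2(C)[C@@H](C1)[C@]3(C)O[C@]3(O[Si](C)(C)C)CC2 | intermediate
11 | 4α-(trimethylsilyloxy)-5αH-eudesm-11-en-3-one | C=C(C)[C@@H]1CC[C@]2(C)[C@@H](C1)[C@](C)(O[Si](C)(C)C)C(=O)CC2 | intermediate
12 | 4α-hydroxy-5αH-eudesm-11-en-3-one (4β-methyl) | C=C(C)[C@@H]1CC[C@]2(C)[C@@H](C1)[C@](C)(O)C(=O)CC2 | intermediate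
13 | 4α-hydroxy-5αH-eudesma-1,11-dien-3-one | C=C(C)[C@@H]1CC[C@]2(C)[C@@H](C1)[C@](C)(O)C(=O)C=C2 | intermediate
14 | 1α,2α-epoxy-4α-hydroxy-5αH-eudesm-11-en-3-one | C=C(C)[C@@H]1CC[C@]2(C)[C@@H](C1)[C@](C)(O)C(=O)[C@@H]3O[C@@H]32 | intermediate
15 | hydrazone of 14 | C=C(C)[C@@H]1CC[C@]2(C)[C@@H](C1)[C@](C)(O)C(=NN)[C@@H]3O[C@@H]32 | intermediate
16 | 5αH-eudesma-2,11-diene-1α,4α-diol | C=C(C)[C@@H]1CC[C@]2(C)[C@@H](C1)[C@](C)(O)C=C[C@@H]2O | intermediate
17 | 4α-hydroxy-5αH-eudesma-2,11-dien-1-one | C=C(C)[C@@H]1CC[C@]2(C)[C@@H](C1)[C@](C)(O)C=CC2=O | intermediate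
18 | 4α-hydroxy-5αH-eudesm-11-en-1-one | C=C(C)[C@@H]1CC[C@]2(C)[C@@H](C1)[C@](C)(O)CCC2=O | intermediate
19 | (methoxymethyl)triphenylphosphonium chloride | COC[P+](c1ccccc1)(c1ccccc1)c1ccccc1.[Cl-] | starting material
20 | 1-(methoxymethylidene)-5αH-eudesm-11-en-4α-ol (E/Z mixture) | C=C(C)[C@@H]1CC[C@]2(C)[C@@H](C1)[C@](C)(O)CCC2=COC | intermediate
21 | 4α-hydroxy-5αH-eudesm-11-ene-1β-carbaldehyde | C=C(C)[C@@H]1CC[C@]2(C)[C@@H](C1)[C@](C)(O)CC[C@H]2C=O | intermediate
22 | (triphenylphosphoranylidene)acetaldehyde | O=CC=P(c1ccccc1)(c1ccccc1)c1ccccc1 | starting material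
23 | (E)-3-(4α-hydroxy-5αH-eudesm-11-en-1β-yl)prop-2-enal | C=C(C)[C@@H]1CC[C@]2(C)[C@@H](C1)[C@](C)(O)CC[C@H]2/C=C/C=O | intermediate
24 | α-methoxystyrene, (1-methoxyethenyl)benzene | C=C(OC)c1ccccc1 | starting material
25 | 4-(4α-hydroxy-5αH-eudesm-11-en-1β-yl)-2-methoxy-2-phenyl-3,4-dihydro-2H-pyran (C4 as C4' of the target; ketal carbon either way) | C=C(C)[C@@H]1CC[C@]2(C)[C@@H](C1)[C@](C)(O)CC[C@H]2[C@H]1CC(OC)(c2ccccc2)OC=C1 | intermediate
26 | 2-phenyl-4-[4α-(trimethylsilyloxy)-5αH-eudesm-11-en-1β-yl]-4H-pyran (C4 as C4' of the target) | C=C(C)[C@@H]1CC[C@]2(C)[C@@H](C1)[C@](C)(O[Si](C)(C)C)CC[C@H]2[C@H]1C=C(c2ccccc2)OC=C1 | intermediate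
27 | dimethyl squarate | COC1=C(OC)C(=O)C1=O | starting material
28 | 4-hydroxy-2,3-dimethoxycyclobut-2-en-1-one (racemic) | COC1=C(OC)C(O)C1=O | intermediate
29 | 3-methoxycyclobut-3-ene-1,2-dione | COC1=CC(=O)C1=O | intermediate
30 | {6-phenyl-4-[4α-(trimethylsilyloxy)-5αH-eudesm-11-en-1β-yl]-4H-pyran-2-yl}lithium | C=C(C)[C@@H]1CC[C@]2(C)[C@@H](C1)[C@](C)(O[Si](C)(C)C)CC[C@H]2[C@H]1C=C(c2ccccc2)OC([Li])=C1 | intermediate
31 | 4-hydroxy-3-methoxy-4-{6-phenyl-4-[4α-(trimethylsilyloxy)-5αH-eudesm-11-en-1β-yl]-4H-pyran-2-yl}cyclobut-2-en-1-one (carbinol carbon either way) | C=C(C)[C@@H]1CC[C@]2(C)[C@@H](C1)[C@](C)(O[Si](C)(C)C)CC[C@H]2[C@H]1C=C(c2ccccc2)OC(=C1)C1(O)C(OC)=CC1=O | intermediate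
32 | 4-hydroxy-3-methoxy-4-(pyran-2-yl)buta-1,3-dien-1-one (dienylketene; pyranyl group cis to the ketene-bearing carbon; pyranyl as in 31) | C=C(C)[C@@H]1CC[C@]2(C)[C@@H](C1)[C@](C)(O[Si](C)(C)C)CC[C@H]2[C@H]1C=C(c2ccccc2)OC(=C1)C(/O)=C(/OC)C=C=O | intermediate
33 | 7'-methoxy-2'-phenyl-4'-[4α-(trimethylsilyloxy)-5αH-eudesm-11-en-1β-yl]-4'H-chromene-5',8'-diol (4'S) | C=C(C)[C@@H]1CC[C@]2(C)[C@@H](C1)[C@](C)(O[Si](C)(C)C)CC[C@H]2[C@H]1C=C(c2ccccc2)Oc2c(O)c(OC)cc(O)c21 | intermediate
34 | 5',7',8'-trimethoxy-2'-phenyl-4'-[4α-(trimethylsilyloxy)-5αH-eudesm-11-en-1β-yl]-4'H-chromene (4'S) | C=C(C)[C@@H]1CC[C@]2(C)[C@@H](C1)[C@](C)(O[Si](C)(C)C)CC[C@H]2[C@H]1C=C(c2ccccc2)Oc2c(OC)c(OC)cc(OC)c21 | intermediate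
35 | 1β-[(4'S)-5',7',8'-trimethoxy-2'-phenyl-4'H-chromen-4'-yl]-5αH-eudesm-11-en-4α-ol | C=C(C)[C@@H]1CC[C@]2(C)[C@@H](C1)[C@](C)(O)CC[C@H]2[C@H]1C=C(c2ccccc2)Oc2c(OC)c(OC)cc(OC)c21 | target

**Totals**

Total step count: 18.
Longest linear sequence: 17 steps (steps 1–13 and 15–18; step 14 is a one-step side branch).

**Steps most likely to fail**

Step 15. The base may abstract the doubly allylic C4–H instead of the O–CH= proton, the lithiated 4H-pyran may decompose before it is trapped, and addition to the wrong carbonyl of 29 would scramble the oxygen pattern. The fallback sets out from 25 and comes back at 34. The heterocycle is metallated while it is still an ordinary 3,4-dihydro-2H-pyran, for which α-lithiation and the Moore cyclisation of the resulting adducts are established. Silylation of 25 (TMSCl, imidazole, DMF) gives the trimethylsilyl ether F3. t-BuLi (THF, −78 → 0 °C) gives the 6-lithiodihydropyran F4, which adds to 29 to give the dihydropyranyl cyclobutenone F5. Heating in toluene gives the 2'-methoxyflavan hydroquinone F6, and methylation (Me2SO4, K2CO3) gives the tetramethoxy ketal F7. TMSOTf/Et3N then removes methanol across C2'–C3' and gives 34.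

Step 16. The ketene may be captured by the carbinol oxygen (furanone formation) if ring opening is not fully torquoselective, the 4H-pyran unit may degrade at 110 °C, and the hydroquinone may oxidise to the quinone on handling. The fallback sets out from 26 and comes back at 34. The carbinol oxygen is capped before the rearrangement: lithiation of 26 and addition to 29 as in step 15, with the alkoxide quenched by MeOTf instead of NH4Cl, gives the 3,4-dimethoxycyclobutenone F8. Thermolysis in toluene gives directly the air-stable 5'-hydroxy-7',8'-dimethoxyflavene F9, which cannot lactonise on the way. A single O-methylation (Me2SO4, K2CO3) then gives 34.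

Step 12. Cycloaddition at the neopentyl-like β-carbon may be slow, the enol ether may add to the carbonyl group or oligomerise under Lewis acid, and the facial selectivity next to C1 may be low. The fallback sets out from 23 and comes back at 26. The C3'–C4' bond is made under catalyst control in a stepwise Mukaiyama–Michael reaction: enal 23, 1-phenyl-1-(trimethylsilyloxy)ethene and the trifluoroacetate salt of (2S,5S)-5-benzyl-2-tert-butyl-3-methylimidazolidin-4-one (iminium catalysis, tert-butanol/isopropanol, −20 °C) give the δ-keto aldehyde F1. The benzyl group of the catalyst shields one face of the iminium ion, so the nucleophile should be sent to the face that the substrate also prefers. Acid-catalysed cyclodehydration of this 1,5-dicarbonyl compound (PPTS, 4 Å molecular sieves, toluene, 80 °C) gives the hydroxy-4H-pyran F2. Silylation (TMSOTf, 2,6-lutidine, CH2Cl2, −78 °C) gives 26.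

**Further compounds**

F1 | step 12 | 3-(4α-hydroxy-5αH-eudesm-11-en-1β-yl)-5-oxo-5-phenylpentanal (C3 as C4' of the target) | C=C(C)[C@@H]1CC[C@]2(C)[C@@H](C1)[C@](C)(O)CC[C@H]2[C@H](CC=O)CC(=O)c1ccccc1
F2 | step 12 | 4-(4α-hydroxy-5αH-eudesm-11-en-1β-yl)-2-phenyl-4H-pyran | C=C(C)[C@@H]1CC[C@]2(C)[C@@H](C1)[C@](C)(O)CC[C@H]2[C@H]1C=C(c2ccccc2)OC=C1
F3 | step 15 | 2-methoxy-2-phenyl-4-[4α-(trimethylsilyloxy)-5αH-eudesm-11-en-1β-yl]-3,4-dihydro-2H-pyran | C=C(C)[C@@H]1CC[C@]2(C)[C@@H](C1)[C@](C)(O[Si](C)(C)C)CC[C@H]2[C@H]1CC(OC)(c2ccccc2)OC=C1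
F4 | step 15 | 6-lithio derivative of F3 | C=C(C)[C@@H]1CC[C@]2(C)[C@@H](C1)[C@](C)(O[Si](C)(C)C)CC[C@H]2[C@H]1CC(OC)(c2ccccc2)OC([Li])=C1
F5 | step 15 | 4-hydroxy-3-methoxy-4-{2-methoxy-2-phenyl-4-[4α-(trimethylsilyloxy)-5αH-eudesm-11-en-1β-yl]-3,4-dihydro-2H-pyran-6-yl}cyclobut-2-en-1-one | C=C(C)[C@@H]1CC[C@]2(C)[C@@H](C1)[C@](C)(O[Si](C)(C)C)CC[C@H]2[C@H]1CC(OC)(c2ccccc2)OC(=C1)C1(O)C(OC)=CC1=O
F6 | step 15 | 2',7'-dimethoxy-2'-phenyl-4'-[4α-(trimethylsilyloxy)-5αH-eudesm-11-en-1β-yl]chromane-5',8'-diol | C=C(C)[C@@H]1CC[C@]2(C)[C@@H](C1)[C@](C)(O[Si](C)(C)C)CC[C@H]2[C@H]1CC(OC)(c2ccccc2)Oc2c(O)c(OC)cc(O)c21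
F7 | step 15 | 2',5',7',8'-tetramethoxy-2'-phenyl-4'-[4α-(trimethylsilyloxy)-5αH-eudesm-11-en-1β-yl]chromane | C=C(C)[C@@H]1CC[C@]2(C)[C@@H](C1)[C@](C)(O[Si](C)(C)C)CC[C@H]2[C@H]1CC(OC)(c2ccccc2)Oc2c(OC)c(OC)cc(OC)c21
F8 | step 16 | 3,4-dimethoxy-4-{6-phenyl-4-[4α-(trimethylsilyloxy)-5αH-eudesm-11-en-1β-yl]-4H-pyran-2-yl}cyclobut-2-en-1-one | C=C(C)[C@@H]1CC[C@]2(C)[C@@H](C1)[C@](C)(O[Si](C)(C)C)CC[C@H]2[C@H]1C=C(c2ccccc2)OC(=C1)C1(OC)C(OC)=CC1=O
F9 | step 16 | 7',8'-dimethoxy-2'-phenyl-4'-[4α-(trimethylsilyloxy)-5αH-eudesm-11-en-1β-yl]-4'H-chromen-5'-ol | C=C(C)[C@@H]1CC[C@]2(C)[C@@H](C1)[C@](C)(O[Si](C)(C)C)CC[C@H]2[C@H]1C=C(c2ccccc2)Oc2c(OC)c(OC)cc(O)c21
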